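The pitfall in Wednesday's flask is to hold incoming ligand constant, the pseudo-first-order shortcut, when 4.50 mM of it stands against 5.0 mM of starting complex.

| flask | starting complex | incoming ligand | scavenger | remark | time |
|---|---|---|---|---|---|
| Wednesday's | 5 mM | 4.5 mM | 5 mM | the very flask that is asked about, followed so far |  |
| Tuesday's | 5 mM | 9 mM | 5 mM | run made earlier |  |
| flask | 5.0 mM | 4.50 mM | 5.00 mM |  | 2.0 min |

| run | time / s | starting complex / % | complex with two exchanged / % |
|---|---|---|---|
| Wednesday's | 10.0 | 93 | 1 |
| Wednesday's | 25.0 | 87 | 3 |
| Tuesday's | 10.0 | 87 | 1 |
| Tuesday's | 15.0 | 83 | 4 |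
| Tuesday's | 40.0 | 59 | 11 |
| Tuesday's | 80.0 | 45 | 26 |

(scatter of a reading: 1.5 percentage points)

- leaving ligand is meant together with its idle adduct
- the analysis behind the earlier runs scatters by 1.5 percentage points, standard deviation
- what may be going on: leaving ligand + incoming ligand <-> idle adduct; scavenger + leaving ligand -> scavenged by-product; complex with two exchanged + incoming ligand <-> leaving ligand + complex with three exchanged; complex with one exchanged + incoming ligand <-> leaving ligand + complex with two exchanged; starting complex + incoming ligand <-> leaving ligand + complex with one exchanged
- the earlier runs do not show how much of incoming ligand is bound; that part of a forecast is a guess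

- part of the starting complex that has reacted at 2.0 min
- share of the unused incoming ligand that is free and not bound as idle adduct, at 2.0 min

In the first instants of Wednesday's flask, at 10.0 s, starting complex reads 93 % and complex with two exchanged 1 %, within the scatter, so you are watching the first exchange.

For the middle, take Tuesday's flask, read out to 80.0 s. Counting one ligand per starting complex gone and one more per complex with two exchanged, and leaving out complex with three exchanged, which the readings do not show, it spent by this count 2.60 mM by 40.0 s, so its mean c(incoming ligand), halfway between start and end, was 7.70 mM. That gives, as a reading with its scatter, the mean-ligand rate constant, the logarithm of charged over remaining starting complex, divided by mean ligand and time: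

k = 0.00171 mM⁻¹ s⁻¹

Tuesday's last reading gives, by the same count, 1.47 ligand spent per starting complex reacted, and I carry that figure over to the end of Wednesday's flask as an estimate.

For Wednesday's flask at 2.0 min, my reckoning first guesses 50.0 % reacted:

mean c(incoming ligand) = 2.66 mM, reacted 42.1 %

mean c(incoming ligand) = 2.95 mM, reacted 45.5 %

I commit to the middle, 43.8 %. By the same count Tuesday's flask spent 2.60 mM in its first 40.0 s and then 1.45 mM in the next 40.0 s, less, so its ligand curve reads as sagging below a straight line, and if Wednesday's flask does the same, my figure leans high.

The forecast gives 39 % (33 % to 46 %) reacted, below mine, and 85 % (55 % to 99 %) free: “Ligand is used by both steps, so on Wednesday it starves.”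

The flask gives 40.9 % reacted and 99.7 % free.

    leaving ligand + incoming ligand ⇌ idle adduct, settled at all times (K = 120 M⁻¹)
    scavenger + leaving ligand → scavenged by-product (k = 250 M⁻¹ s⁻¹)
    complex with two exchanged + incoming ligand ⇌ leaving ligand + complex with three exchanged (K = 100, k = 1.10 M⁻¹ s⁻¹)
    complex with one exchanged + incoming ligand ⇌ leaving ligand + complex with two exchanged (K = 49.0, k = 3.30 M⁻¹ s⁻¹)
    starting complex + incoming ligand ⇌ leaving ligand + complex with one exchanged (K = 4.10, k = 1.60 M⁻¹ s⁻¹)

In Wednesday's flask incoming ligand ends at 33 % of its charge, less than the 59 % of its charge for starting complex. Turned around, k says this result needs a mean c(incoming ligand) of 2.56 mM, below the straight-line 2.99 mM.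

On the neighbour charged with 1.1 mM, start from a mean of 0.550 mM: reacted 10.7 %; then mean 0.706 mM: reacted 13.5 %. The middle is 12.1 %, and the neighbour gives 12.5 %.

Readings and results were generated by integration for an exercise, and the scatter is random.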